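The dihydrofuran ring is closed last, at the aryl–oxygen bond O1–C7a, by palladium-catalysed intramolecular etherification of an open-chain (1S,2S)-1,2-diarylpropan-1-ol whose ring B carries chlorine at the future C7a. The step exploits that O1 sits on the benzylic carbon C2 and that C7a is ortho to C3a: neither stereocentre is a reacting atom, so the trans C2/C3 array, set beforehand by ketone α-arylation and a dynamic kinetic resolution hydrogenation, passes into the ring untouched. The chlorine is placed between bromine and the C7 methoxy group by directed lithiation; the erythro diol derives from (S)-lactate by chelation-controlled reduction.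

Key step: step 11

Remark: the SMILES is read as the (2S,3S)-trans-2-aryl-3-methyl-2,3-dihydrobenzofuran with a (1R,2S) (erythro) propane-1,2-diol at C5; benzofuran numbering (O1, C2, C3, C3a, C4 to C7, C7a) is used, ring A is the pendant aryl group and ring B the fused benzene ring. Compounds 1, 3 and 10 are taken as commercially available.

Step 1
Reactants: 1 ethyl (S)-2-(benzyloxy)propanoate
Product: 2 (S)-2-(benzyloxy)-N-methoxy-N-methylpropanamide
Conditions: MeNH(OMe)·HCl, i-PrMgCl, THF, −20 °C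
Reagents that add atoms: N,O-dimethylhydroxylamine hydrochloride, CNOC.Cl
Why: Weinreb amide formation by aminolysis of the ester with the chloromagnesium amide at low temperature should leave the α-alkoxy stereocentre untouched.

Step 2
Reactants: 3 1,3-dibromo-5-methoxybenzene; 2 (S)-2-(benzyloxy)-N-methoxy-N-methylpropanamide
Product: 5 (S)-2-(benzyloxy)-1-(3-bromo-5-methoxyphenyl)propan-1-one, via aryllithium 4 (not isolated)
Conditions: n-BuLi (1 equiv), Et2O, −78 °C; then 2, THF, −78 to 0 °C; aq NH4Cl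
Reagents that add atoms: none
Why: Mono bromine–lithium exchange of the symmetrical dibromide followed by Weinreb ketone synthesis should stop at the ketone through the chelated tetrahedral intermediate, with the lactate stereocentre retained.

Step 3
Reactants: 5 (S)-2-(benzyloxy)-1-(3-bromo-5-methoxyphenyl)propan-1-one
Product: 6 (1R,2S)-2-(benzyloxy)-1-(3-bromo-5-methoxyphenyl)propan-1-ol
Conditions: Zn(BH4)2, Et2O, −20 °C
Reagents that add atoms: none
Why: Chelation-controlled (Cram chelate) reduction, in which zinc bridges the carbonyl and benzyloxy oxygens and hydride adds to the face anti to the methyl group, should set C1 as R and give the anti (erythro) alcohol.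

Step 4
Reactants: 6 (1R,2S)-2-(benzyloxy)-1-(3-bromo-5-methoxyphenyl)propan-1-ol
Product: 7 [(1R,2S)-2-(benzyloxy)-1-(3-bromo-5-methoxyphenyl)propoxy](tert-butyl)dimethylsilane
Conditions: TBSOTf, 2,6-lutidine, CH2Cl2, 0 °C
Reagents that add atoms: tert-butyldimethylsilyl trifluoromethanesulfonate, CC(C)(C)[Si](C)(C)OS(=O)(=O)C(F)(F)F
Why: Silylation of the secondary benzylic alcohol masks the only free hydroxyl so that it cannot compete as a nucleophile or hydride donor in the later base- and palladium-mediated steps.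

Step 5
Reactants: 7 [(1R,2S)-2-(benzyloxy)-1-(3-bromo-5-methoxyphenyl)propoxy](tert-butyl)dimethylsilane
Product: 9 [(1R,2S)-2-(benzyloxy)-1-(3-bromo-4-chloro-5-methoxyphenyl)propoxy](tert-butyl)dimethylsilane, via aryllithium 8 (not isolated)
Conditions: LiN(i-Pr)2, THF, −78 °C; then C2Cl6, −78 °C to rt
Reagents that add atoms: hexachloroethane, ClC(Cl)(Cl)C(Cl)(Cl)Cl
Why: Directed ortho-metalation should occur at the one C–H flanked by bromine and methoxy (the most acidic site), and electrophilic chlorination at −78 °C should trap the aryllithium before it loses LiBr.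

Step 6
Reactants: 10 3-hydroxy-4,5-dimethoxybenzaldehyde
Product: 11 3-(benzyloxy)-4,5-dimethoxybenzaldehyde
Conditions: BnBr, K2CO3, DMF, rt
Reagents that add atoms: benzyl bromide, BrCc1ccccc1
Why: Williamson etherification of the phenoxide protects the ring A phenol as a base-stable benzyl ether.

Step 7
Reactants: 11 3-(benzyloxy)-4,5-dimethoxybenzaldehyde
Product: 12 1-[3-(benzyloxy)-4,5-dimethoxyphenyl]propan-1-ol (racemic)
Conditions: EtMgBr, THF, 0 °C; aq NH4Cl
Reagents that add atoms: ethylmagnesium bromide, CC[Mg]Br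
Why: Grignard addition to the aldehyde gives the secondary alcohol, whose configuration is irrelevant because it is oxidised next.

Step 8
Reactants: 12 1-[3-(benzyloxy)-4,5-dimethoxyphenyl]propan-1-ol
Product: 13 1-[3-(benzyloxy)-4,5-dimethoxyphenyl]propan-1-one
Conditions: Dess–Martin periodinane, NaHCO3, CH2Cl2, rt
Reagents that add atoms: none
Why: Dess–Martin oxidation of the benzylic alcohol should give the propiophenone under neutral conditions.

Step 9
Reactants: 13 1-[3-(benzyloxy)-4,5-dimethoxyphenyl]propan-1-one; 9 [(1R,2S)-2-(benzyloxy)-1-(3-bromo-4-chloro-5-methoxyphenyl)propoxy](tert-butyl)dimethylsilane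
Product: 14 1-[3-(benzyloxy)-4,5-dimethoxyphenyl]-2-{5-[(1R,2S)-2-(benzyloxy)-1-(tert-butyldimethylsilyloxy)propyl]-2-chloro-3-methoxyphenyl}propan-1-one (both C2 epimers)
Conditions: Pd2(dba)3 (cat.), Xantphos (cat.), NaOtBu, toluene, 80 °C
Reagents that add atoms: none
Why: Palladium-catalysed ketone α-arylation should join the sodium enolate to the C–Br bond, which undergoes oxidative addition far more readily than the doubly flanked C–Cl bond with this bisphosphine; the new α-centre is left as an epimer mixture on purpose.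

Step 10
Reactants: 14 1-[3-(benzyloxy)-4,5-dimethoxyphenyl]-2-{5-[(1R,2S)-2-(benzyloxy)-1-(tert-butyldimethylsilyloxy)propyl]-2-chloro-3-methoxyphenyl}propan-1-one
Product: 15 (1S,2S)-1-[3-(benzyloxy)-4,5-dimethoxyphenyl]-2-{5-[(1R,2S)-2-(benzyloxy)-1-(tert-butyldimethylsilyloxy)propyl]-2-chloro-3-methoxyphenyl}propan-1-ol
Conditions: trans-RuCl2[(R)-xylbinap][(R)-daipen] (cat.), KOtBu (cat.), H2 (10 atm), i-PrOH/THF, 30 °C
Reagents that add atoms: none
Why: Noyori asymmetric hydrogenation with dynamic kinetic resolution: the base epimerises the acidic α-aryl centre, the catalyst (this enantiomer by analogy with aryl alkyl ketones) should set the carbinol as S, and the Felkin–Anh preference selects the (2S)-epimer as the fast-reacting one, so both new centres converge on (1S,2S).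

Step 11
Reactants: 15 (1S,2S)-1-[3-(benzyloxy)-4,5-dimethoxyphenyl]-2-{5-[(1R,2S)-2-(benzyloxy)-1-(tert-butyldimethylsilyloxy)propyl]-2-chloro-3-methoxyphenyl}propan-1-ol
Product: 16 (2S,3S)-2-[3-(benzyloxy)-4,5-dimethoxyphenyl]-5-[(1R,2S)-2-(benzyloxy)-1-(tert-butyldimethylsilyloxy)propyl]-7-methoxy-3-methyl-2,3-dihydrobenzofuran
Conditions: Pd(OAc)2 (cat.), 2-(di-tert-butylphosphino)-1,1'-binaphthyl (cat.), Cs2CO3, toluene, 80 °C
Reagents that add atoms: none
Why: Zerovalent palladium formed from Pd(OAc)2 and the bulky phosphine should insert into the C7a–Cl bond of ring B, the carbonate converts the free C2 hydroxyl into an alkoxide bound to divalent palladium in a six-membered chelate, and C–O reductive elimination forms O1–C7a. The closest known reaction type is the palladium-catalysed intramolecular etherification of ortho-haloaryl alcohols (Buchwald–Hartwig-type C–O coupling, the catalytic counterpart of the Ullmann ether synthesis). The five-membered dihydrofuran ring closes in a 5-exo sense at the ipso carbon through that six-membered palladacycle. No stereocentre is created: neither C2 nor C3 is a reacting atom, so the (1S,2S) open-chain array becomes the (2S,3S) trans ring array with retention, aryl and methyl on opposite faces. Reductive elimination must outrun β-hydride elimination of the benzylic C2–H, which the di-tert-butyl biaryl phosphine is chosen to secure. A single nucleophile and a single electrophilic site are secured by the silyl and benzyl ethers on all other oxygens and by C–Cl being the only carbon–halogen bond, and aryne formation is excluded because C7a is flanked by C7–OMe and C3a.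

Step 12
Reactants: 16 (2S,3S)-2-[3-(benzyloxy)-4,5-dimethoxyphenyl]-5-[(1R,2S)-2-(benzyloxy)-1-(tert-butyldimethylsilyloxy)propyl]-7-methoxy-3-methyl-2,3-dihydrobenzofuran
Product: 17 (1R,2S)-2-(benzyloxy)-1-{(2S,3S)-2-[3-(benzyloxy)-4,5-dimethoxyphenyl]-7-methoxy-3-methyl-2,3-dihydrobenzofuran-5-yl}propan-1-ol
Conditions: Bu4NF, THF, 0 °C to rt; aq NH4Cl
Reagents that add atoms: none
Why: Fluoride-induced desilylation should free the benzylic alcohol without acid, which avoids ionisation and epimerisation of the para-alkoxybenzylic carbinol.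

Step 13
Reactants: 17 (1R,2S)-2-(benzyloxy)-1-{(2S,3S)-2-[3-(benzyloxy)-4,5-dimethoxyphenyl]-7-methoxy-3-methyl-2,3-dihydrobenzofuran-5-yl}propan-1-ol
Product: 18 (1R,2S)-1-[(2S,3S)-2-(3-hydroxy-4,5-dimethoxyphenyl)-7-methoxy-3-methyl-2,3-dihydrobenzofuran-5-yl]propane-1,2-diol
Conditions: H2 (1 atm), Pd/C (10 %), EtOAc, rt
Reagents that add atoms: none
Why: Catalytic hydrogenolysis should cleave the phenolic and the aliphatic benzyl ether, while the neutral medium and low pressure are expected to spare the secondary benzylic alcohol and the benzylic C2–O1 bond.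

Compound list
1 | ethyl (S)-2-(benzyloxy)propanoate | CCOC(=O)[C@H](C)OCc1ccccc1 | starting material
2 | (S)-2-(benzyloxy)-N-methoxy-N-methylpropanamide | CON(C)C(=O)[C@H](C)OCc1ccccc1 | intermediate
3 | 1,3-dibromo-5-methoxybenzene | COc1cc(Br)cc(Br)c1 | starting material
4 | (3-bromo-5-methoxyphenyl)lithium | COc1cc(Br)cc([Li])c1 | intermediate
5 | (S)-2-(benzyloxy)-1-(3-bromo-5-methoxyphenyl)propan-1-one | COc1cc(Br)cc(C(=O)[C@H](C)OCc2ccccc2)c1 | intermediate
6 | (1R,2S)-2-(benzyloxy)-1-(3-bromo-5-methoxyphenyl)propan-1-ol | COc1cc(Br)cc([C@@H](O)[C@H](C)OCc2ccccc2)c1 | intermediate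
7 | [(1R,2S)-2-(benzyloxy)-1-(3-bromo-5-methoxyphenyl)propoxy](tert-butyl)dimethylsilane | COc1cc(Br)cc([C@@H](O[Si](C)(C)C(C)(C)C)[C@H](C)OCc2ccccc2)c1 | intermediate
8 | {4-[(1R,2S)-2-(benzyloxy)-1-(tert-butyldimethylsilyloxy)propyl]-2-bromo-6-methoxyphenyl}lithium | COc1cc([C@@H](O[Si](C)(C)C(C)(C)C)[C@H](C)OCc2ccccc2)cc(Br)c1[Li] | intermediate
9 | [(1R,2S)-2-(benzyloxy)-1-(3-bromo-4-chloro-5-methoxyphenyl)propoxy](tert-butyl)dimethylsilane | COc1cc([C@@H](O[Si](C)(C)C(C)(C)C)[C@H](C)OCc2ccccc2)cc(Br)c1Cl | intermediate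
10 | 3-hydroxy-4,5-dimethoxybenzaldehyde | O=Cc1cc(O)c(OC)c(OC)c1 | starting material
11 | 3-(benzyloxy)-4,5-dimethoxybenzaldehyde | O=Cc1cc(OC)c(OC)c(OCc2ccccc2)c1 | intermediate
12 | 1-[3-(benzyloxy)-4,5-dimethoxyphenyl]propan-1-ol (racemic) | CCC(O)c1cc(OC)c(OC)c(OCc2ccccc2)c1 | intermediate
13 | 1-[3-(benzyloxy)-4,5-dimethoxyphenyl]propan-1-one | CCC(=O)c1cc(OC)c(OC)c(OCc2ccccc2)c1 | intermediate
14 | 1-[3-(benzyloxy)-4,5-dimethoxyphenyl]-2-{5-[(1R,2S)-2-(benzyloxy)-1-(tert-butyldimethylsilyloxy)propyl]-2-chloro-3-methoxyphenyl}propan-1-one (both C2 epimers) | CC(C(=O)c1cc(OC)c(OC)c(OCc2ccccc2)c1)c1cc([C@@H](O[Si](C)(C)C(C)(C)C)[C@H](C)OCc2ccccc2)cc(OC)c1Cl | intermediate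
15 | (1S,2S)-1-[3-(benzyloxy)-4,5-dimethoxyphenyl]-2-{5-[(1R,2S)-2-(benzyloxy)-1-(tert-butyldimethylsilyloxy)propyl]-2-chloro-3-methoxyphenyl}propan-1-ol | O[C@H](c1cc(OC)c(OC)c(OCc2ccccc2)c1)[C@@H](C)c1cc([C@@H](O[Si](C)(C)C(C)(C)C)[C@H](C)OCc2ccccc2)cc(OC)c1Cl | intermediate
16 | (2S,3S)-2-[3-(benzyloxy)-4,5-dimethoxyphenyl]-5-[(1R,2S)-2-(benzyloxy)-1-(tert-butyldimethylsilyloxy)propyl]-7-methoxy-3-methyl-2,3-dihydrobenzofuran | COc1cc([C@H]2Oc3c(OC)cc([C@@H](O[Si](C)(C)C(C)(C)C)[C@H](C)OCc4ccccc4)cc3[C@@H]2C)cc(OCc2ccccc2)c1OC | intermediate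
17 | (1R,2S)-2-(benzyloxy)-1-{(2S,3S)-2-[3-(benzyloxy)-4,5-dimethoxyphenyl]-7-methoxy-3-methyl-2,3-dihydrobenzofuran-5-yl}propan-1-ol | COc1cc([C@H]2Oc3c(OC)cc([C@@H](O)[C@H](C)OCc4ccccc4)cc3[C@@H]2C)cc(OCc2ccccc2)c1OC | intermediate
18 | (1R,2S)-1-[(2S,3S)-2-(3-hydroxy-4,5-dimethoxyphenyl)-7-methoxy-3-methyl-2,3-dihydrobenzofuran-5-yl]propane-1,2-diol | COc1cc([C@H]2Oc3c(OC)cc([C@@H](O)[C@H](C)O)cc3[C@@H]2C)cc(O)c1OC | target

Total step count: 13. Longest linear sequence: 10 steps (steps 1 to 5, then 9 to 13); steps 6 to 8 form the convergent ring A branch.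

Steps most likely to fail

Step 11 (key step). β-Hydride elimination from the aryl(alkoxo)palladium intermediate may compete with C–O reductive elimination. This would oxidise the benzylic carbinol back to the ketone with loss of chlorine, or erode C2 through reversible hydride transfer. Oxidative addition into the doubly ortho-substituted, electron-rich C–Cl bond may also be slow. The fallback forms the same O1–C7a bond by addition–elimination at a fluoroarene, without a transition metal, and sets out from 7. Lithiation as in step 5 (through 8) and quenching with (PhSO2)2NF should give [(1R,2S)-2-(benzyloxy)-1-(3-bromo-4-fluoro-5-methoxyphenyl)propoxy](tert-butyl)dimethylsilane F1. α-Arylation of 13 with F1 under the step 9 conditions should give 1-[3-(benzyloxy)-4,5-dimethoxyphenyl]-2-{5-[(1R,2S)-2-(benzyloxy)-1-(tert-butyldimethylsilyloxy)propyl]-2-fluoro-3-methoxyphenyl}propan-1-one F2. Hydrogenation as in step 10 should give (1S,2S)-1-[3-(benzyloxy)-4,5-dimethoxyphenyl]-2-{5-[(1R,2S)-2-(benzyloxy)-1-(tert-butyldimethylsilyloxy)propyl]-2-fluoro-3-methoxyphenyl}propan-1-ol F3. Treatment with KN(SiMe3)2 in THF/DMF at 80 °C should then close the ring by intramolecular nucleophilic aromatic substitution of fluoride by the potassium alkoxide, and the route is rejoined at 16.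

Step 10. Epimerisation of the congested α-aryl centre may be slow relative to hydrogenation, or facial discrimination at the hindered ketone may be poor, so that the C3 epimer or the enantiomeric carbinol is carried forward. The fallback sets the two centres separately. α-Bromination of 13 (PhNMe3Br3, THF) should give racemic 2-bromo-1-[3-(benzyloxy)-4,5-dimethoxyphenyl]propan-1-one F4. Bromine–magnesium exchange on 9 (i-PrMgCl·LiCl, THF, −20 °C) should give {5-[(1R,2S)-2-(benzyloxy)-1-(tert-butyldimethylsilyloxy)propyl]-2-chloro-3-methoxyphenyl}magnesium chloride F5, and transmetalation with ZnI2 the corresponding arylzinc iodide F6. A stereoconvergent nickel-catalysed asymmetric Negishi coupling of F4 with F6 (NiCl2·glyme, chiral pybox ligand, glyme/THF, −30 °C) should give (S)-1-[3-(benzyloxy)-4,5-dimethoxyphenyl]-2-{5-[(1R,2S)-2-(benzyloxy)-1-(tert-butyldimethylsilyloxy)propyl]-2-chloro-3-methoxyphenyl}propan-1-one F7, the single (2S)-epimer of 14. Felkin–Anh-controlled reduction with LiBH(s-Bu)3 in THF at −78 °C should then deliver the (1S,2S)-alcohol, rejoining the route at 15.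

Step 9. Carbon–carbon reductive elimination between the ortho-substituted aryl group and the secondary enolate may be slow, letting hydrodebromination or enolate O-arylation at the neighbouring C–Cl bond (benzofuran formation) compete. The fallback arylates a less hindered methyl ketone enolate and introduces the methyl group afterwards; it sets out from 11 and 9. MeMgBr addition to 11 should give 1-[3-(benzyloxy)-4,5-dimethoxyphenyl]ethan-1-ol F8, and Dess–Martin oxidation should give 1-[3-(benzyloxy)-4,5-dimethoxyphenyl]ethan-1-one F9. α-Arylation of F9 (in excess) with 9 under the step 9 conditions should give 1-[3-(benzyloxy)-4,5-dimethoxyphenyl]-2-{5-[(1R,2S)-2-(benzyloxy)-1-(tert-butyldimethylsilyloxy)propyl]-2-chloro-3-methoxyphenyl}ethan-1-one F10. Deprotonation with LiN(i-Pr)2 and C-methylation with MeI in THF at −78 °C should then give 14, where the route is rejoined.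

Further compounds
F1 | step 11 | [(1R,2S)-2-(benzyloxy)-1-(3-bromo-4-fluoro-5-methoxyphenyl)propoxy](tert-butyl)dimethylsilane | COc1cc([C@@H](O[Si](C)(C)C(C)(C)C)[C@H](C)OCc2ccccc2)cc(Br)c1F
F2 | step 11 | 1-[3-(benzyloxy)-4,5-dimethoxyphenyl]-2-{5-[(1R,2S)-2-(benzyloxy)-1-(tert-butyldimethylsilyloxy)propyl]-2-fluoro-3-methoxyphenyl}propan-1-one (both C2 epimers) | CC(C(=O)c1cc(OC)c(OC)c(OCc2ccccc2)c1)c1cc([C@@H](O[Si](C)(C)C(C)(C)C)[C@H](C)OCc2ccccc2)cc(OC)c1F
F3 | step 11 | (1S,2S)-1-[3-(benzyloxy)-4,5-dimethoxyphenyl]-2-{5-[(1R,2S)-2-(benzyloxy)-1-(tert-butyldimethylsilyloxy)propyl]-2-fluoro-3-methoxyphenyl}propan-1-ol | O[C@H](c1cc(OC)c(OC)c(OCc2ccccc2)c1)[C@@H](C)c1cc([C@@H](O[Si](C)(C)C(C)(C)C)[C@H](C)OCc2ccccc2)cc(OC)c1F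
F4 | step 10 | 2-bromo-1-[3-(benzyloxy)-4,5-dimethoxyphenyl]propan-1-one (racemic) | CC(Br)C(=O)c1cc(OC)c(OC)c(OCc2ccccc2)c1
F5 | step 10 | {5-[(1R,2S)-2-(benzyloxy)-1-(tert-butyldimethylsilyloxy)propyl]-2-chloro-3-methoxyphenyl}magnesium chloride | COc1cc([C@@H](O[Si](C)(C)C(C)(C)C)[C@H](C)OCc2ccccc2)cc([Mg]Cl)c1Cl
F6 | step 10 | {5-[(1R,2S)-2-(benzyloxy)-1-(tert-butyldimethylsilyloxy)propyl]-2-chloro-3-methoxyphenyl}zinc iodide | COc1cc([C@@H](O[Si](C)(C)C(C)(C)C)[C@H](C)OCc2ccccc2)cc([Zn]I)c1Cl
F7 | step 10 | (S)-1-[3-(benzyloxy)-4,5-dimethoxyphenyl]-2-{5-[(1R,2S)-2-(benzyloxy)-1-(tert-butyldimethylsilyloxy)propyl]-2-chloro-3-methoxyphenyl}propan-1-one | O=C(c1cc(OC)c(OC)c(OCc2ccccc2)c1)[C@@H](C)c1cc([C@@H](O[Si](C)(C)C(C)(C)C)[C@H](C)OCc2ccccc2)cc(OC)c1Cl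
F8 | step 9 | 1-[3-(benzyloxy)-4,5-dimethoxyphenyl]ethan-1-ol (racemic) | CC(O)c1cc(OC)c(OC)c(OCc2ccccc2)c1
F9 | step 9 | 1-[3-(benzyloxy)-4,5-dimethoxyphenyl]ethan-1-one | CC(=O)c1cc(OC)c(OC)c(OCc2ccccc2)c1
F10 | step 9 | 1-[3-(benzyloxy)-4,5-dimethoxyphenyl]-2-{5-[(1R,2S)-2-(benzyloxy)-1-(tert-butyldimethylsilyloxy)propyl]-2-chloro-3-methoxyphenyl}ethan-1-one | O=C(Cc1cc([C@@H](O[Si](C)(C)C(C)(C)C)[C@H](C)OCc2ccccc2)cc(OC)c1Cl)c1cc(OC)c(OC)c(OCc2ccccc2)c1
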